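(The constants used here are made up; the result is computed.)

The meeting decided to judge this flask by one quantity, the round time, and worked from this scheme and charge.

    partner + free catalyst → catalyst intermediate A (k1 = 21.3 M⁻¹ min⁻¹)
    catalyst intermediate A ⇌ catalyst intermediate B (K2 = 5.2, k2 = 0.0788 min⁻¹)
    starting material + catalyst intermediate B → catalyst intermediate C (k3 = 0.684 M⁻¹ min⁻¹)
    catalyst intermediate C → free catalyst + product (k4 = 0.0402 min⁻¹)
    free catalyst + added ligand ⇌ idle complex (K5 = 7.8 M⁻¹, k5 = 0.154 M⁻¹ min⁻¹)
    gas ⇌ partner, rate k6*(csat - [partner]) (k6 = 0.00466 min⁻¹, csat = 110 mM)

starting material 0.25 M; gas 110 mM (held); free catalyst 25 mM; added ligand 58 mM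

* the form that holds most of the catalyst when 20% of the starting material are converted (catalyst intermediate C / idle complex / catalyst intermediate A / catalyst intermediate B / free catalyst)
* its share of the catalyst then

I argued the rule first. In quasi-steady state every form in the working round passes the same turnover, so such a form's share is its dwell time per turn divided by the sum of the dwell times; the idle complex stands outside the round and enters as time added to each turn.

I then took the dwell times at 20% conversion, where the starting material stands at 0.200 M. Catalyst intermediate C dwells the reciprocal of its exit constant, 24.9 min, and catalyst intermediate B dwells 7.31 min. Catalyst intermediate A dwells 14.1 min, the reciprocal of its forward constant plus B's dwell divided by the equilibrium constant 5.2, which counts the traffic returning from B.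

Free catalyst waits for dissolved partner, so I tried a partner level of 11.0 mM, which gave 4.27 min. I took the idle complex at equilibrium with added ligand as charged, which adds 1.93 min. These add to 52.5 min: the round time T, the time one catalyst takes on average for one whole turn, time as idle complex counted.

I tested the trial partner level. The catalyst charge divided by T carries 0.476 mM min⁻¹, and gas transfer at that trial level supplies 0.461 mM min⁻¹, so the two stand close. Catalyst intermediate C has the longest dwell, so I committed to catalyst intermediate C at 47.4%.

The forecast's author named catalyst intermediate C at 45%, holding that by then “the cycle is near a quasi-steady state”. My share stayed the higher of the two.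

The simulation gives catalyst intermediate C as the resting state, with 42.8% of the catalyst, when this flask reaches that conversion at 2.25 h. Earlier, at 1.47 h, catalyst intermediate C was being made 1.08 times as fast as it was used up, each step taken net. Turned round, the round time gives a rate of making product, the catalyst charge divided by T, of 0.0286 M h⁻¹; the flask's rate at that conversion is 0.0258 M h⁻¹.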